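The readings stem from a simulated flask with made-up constants, noise included.

At the last reading, 6.00 h, the flask read 18% left-handed product. The first 1.00 h gave 6%, but the 3.50 h after 2.50 h gave 8 percentage points, so the curve bends while it still climbs, and right-handed product has not been read.

in all of them: left-handed substrate 1.5 M; right-handed substrate 1.5 M; free catalyst 49 mM
- summer: reagent 1.8 M; the very flask that is asked about, followed so far
- flask: reagent 1.80 M

summer run (percent of the left-handed substrate and right-handed substrate together charged): time / h: left-handed product / % = 0.500: 2; 0.667: 4; 1.00: 6; 1.50: 8; 2.50: 10; 4.00: 13; 6.00: 18

(scatter of a reading: 1.5 percentage points)

- free catalyst is single-handed; left-handed substrate and right-handed substrate are mirror images of each other, charged as a racemate, each of them at the stated concentration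
- no earlier run changes the charge of free catalyst; that part of a forecast is a guess
- no earlier run changes the charge of reagent; that part of a forecast is a guess

* factor on the rate of making left-handed product when 10% of the left-handed substrate and right-handed substrate together are converted if reagent is charged twice over
* factor on the rate when 10% of the left-handed substrate and right-handed substrate together are converted if free catalyst is charged at 500 mM instead

The next person at the bench will find reagent the limiting reagent if each conversion takes one reagent, since the substrates together come to 3.00 M, more than its 1.80 M. The mark, 10% of the substrates together converted, takes 0.300 M, which leaves 1.50 M of reagent, or 3.30 M if reagent is charged twice over, so the reckoning here is a factor of 2.20, assuming first order in reagent. The catalyst charge is not to be touched on trust. The number to carry is the charge factor, new charge over old, 10.2, which is the factor on the rate if the same share of catalyst works at both charges; no run tests that. The forecast gives 1.7 and 15, the second higher than the charge factor, on the reading that “accumulating product ties up the catalyst”.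

The simulation gives 2.27 for reagent and 3.95 for catalyst.

    2 free catalyst ⇌ resting dimer, settled at all times (K = 38.0 M⁻¹)
    reagent + free catalyst + right-handed substrate → free catalyst + right-handed product (k = 1.30 M⁻² h⁻¹)
    2 free catalyst → spent catalyst (k = 3.50 M⁻¹ h⁻¹)
    reagent + free catalyst + left-handed substrate → free catalyst + left-handed product (k = 2.90 M⁻² h⁻¹)

At the mark, free catalyst is 38.0% of the charge in this flask at 1.61 h, but 14.7% with 500 mM, so free catalyst stands at 73.5 mM against 18.6 mM, and the charge factor of 10.2, multiplied by 0.387, comes down to 3.95. At the mark with 500 mM, spent catalyst is 3.20% of the charge and the remaining 82.1% is resting dimer, the resting state. With twice the free catalyst charged, the rate rises by a factor of 1.55, which is 0.775 of that flask's charge factor of 2.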